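# Total synthesis of ferulsinaic acid from (R)-Hajos–Parrish ketone

## Retrosynthetic overview

1. C–O bond: Mitsunobu coupling of umbelliferone (coumarin bought intact) with the C2‑CH2OH cyclopentane. The acid is carried as its methyl ester.
2. C2/C3 (trans CH2OH/CH3): from a tetrasubstituted cyclopentene‑carbaldehyde by 1,4‑hydride addition and CHO epimerisation. The enal comes from an enol triflate, which comes from the α‑methyl ketone.
3. C5 isobutenyl and C1 propanoate (cis): from a Wittig reaction after ozonolytic C4–C5 scission of the six‑membered ring of a cis‑hydrindane silyl enol ether.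
4. The cis‑hydrindane comes from 1,4‑reduction of (R)‑Hajos–Parrish ketone, which supplies the quaternary centre.
5. Ring order: no ring is built. The cyclopentane is the five‑membered ring of the Hajos–Parrish ketone, its six‑membered ring is sacrificed, and the coumarin is attached last.

**Assumption:** (R)‑(–)‑Hajos–Parrish ketone is purchasable. If not, it takes two steps from 2‑methylcyclopentane‑1,3‑dione, methyl vinyl ketone and D‑proline.

**Target locants and descriptors:** C1 is the quaternary carbon, C2 bears CH2OAr, C3 bears CH3, C4 is CH2 and C5 bears the isobutenyl group. The target is (1R,2R,3S,5S).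

**Faces:** 1‑CH3 and 2‑CH2OAr lie on the "top" face. The propanoate chain, 3‑CH3 and the isobutenyl group lie on the "bottom" face.

**Atom mapping from the Hajos–Parrish (HP) ketone:**

| HP atom | Target position |
|---|---|
| C7a | C1 |
| C1 | C2 |
| C2 | C3 |
| C3 | C4 |
| C3a | C5 |
| C4 | isobutenyl CH |
| C7–C6–C5 | propanoate chain |

## Forward route

**Step 1**
- Reactants: 1, (R)‑Hajos–Parrish ketone
- Product: 2, (3aS,7aR)‑5‑(TBSO)‑7a‑methyl‑2,3,3a,6,7,7a‑hexahydro‑1H‑inden‑1‑one. It is cis‑fused (3a‑H and 7a‑CH3 on the same face) with the enol ether at C4=C5.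
- Conditions: [(Ph3P)CuH]6 (0.4 equiv), TBSCl (2.5 equiv), toluene, 0 °C → rt
- Reagents that add atoms: TBSCl, CC(C)(C)[Si](C)(C)Cl
- Why: Stryker conjugate reduction with reductive silylation touches only the enone and fixes the enol ether regiochemistry; Cu–H, like cuprates and H2/Pd on hydrindenones, should add at C3a syn to the angular methyl, giving the cis‑hydrindane and setting target C5.

**Step 2**
- Reactants: 2
- Product: 3, (3aS,7aR)‑5‑(TBSO)‑2,7a‑dimethyl‑2,3,3a,6,7,7a‑hexahydro‑1H‑inden‑1‑one (C2 epimer mixture)
- Conditions: LDA (1.1 equiv), THF, –78 °C; MeI (3 equiv), –78 → –20 °C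
- Reagents that add atoms: iodomethane, CI
- Why: Kinetic enolate alkylation, with C2 the only enolisable position; the new stereocentre is irrelevant because step 3 removes it.

**Step 3**
- Reactants: 3
- Product: 4, (3aS,7aR)‑5‑(TBSO)‑2,7a‑dimethyl‑3a,6,7,7a‑tetrahydro‑3H‑inden‑1‑yl triflate, with C1(OTf)=C2(CH3)
- Conditions: KHMDS (1.3 equiv), THF, –78 → –30 °C; Comins' reagent, –78 → 0 °C
- Reagents that add atoms: Comins' reagent, FC(F)(F)S(=O)(=O)N(c1ccc(Cl)cn1)S(=O)(=O)C(F)(F)F
- Why: O‑triflation of the only possible enolate (Comins enol‑triflate synthesis); the TBS enol ether is inert to amide bases.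

**Step 4**
- Reactants: 4
- Product: 5, 3‑[(1R,5R)‑5‑formyl‑1,3‑dimethyl‑2‑(triflyloxy)cyclopent‑2‑en‑1‑yl]propanoic acid
- Conditions: O3 (Sudan III end point), CH2Cl2/MeOH 4:1, –78 °C; Me2S, → rt; aqueous citric acid work‑up
- Reagents that add atoms: ozone, [O-][O+]=O
- Why: Criegee ozonolysis cleaves the electron‑rich silyl enol ether far faster than the electron‑poor tetrasubstituted vinyl triflate; it gives C4 as CHO and C5 as a silyl ester that hydrolyses to CO2H, under neutral conditions that preserve the α‑stereocentre.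

**Step 5**
- Reactants: 5
- Product: 6, methyl 3‑[(1R,5R)‑5‑formyl‑1,3‑dimethyl‑2‑(triflyloxy)cyclopent‑2‑en‑1‑yl]propanoate
- Conditions: TMSCHN2 (1.2 equiv), toluene/MeOH 4:1, 0 °C
- Reagents that add atoms: (trimethylsilyl)diazomethane, C[Si](C)(C)C=[N+]=[N-]
- Why: Base‑free diazoalkane esterification masks the acid for the Wittig and Mitsunobu steps without epimerising the aldehyde.

**Step 6**
- Reactants: 6; 7, isopropyltriphenylphosphonium iodide
- Product: 8, methyl 3‑[(1R,5S)‑1,3‑dimethyl‑5‑(2‑methylprop‑1‑en‑1‑yl)‑2‑(triflyloxy)cyclopent‑2‑en‑1‑yl]propanoate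
- Conditions: 7 (1.3 equiv), n‑BuLi (1.25 equiv), THF, 0 °C; add 6 at –78 °C, → 0 °C
- Reagents that add atoms: 7, CC(C)[P+](c1ccccc1)(c1ccccc1)c1ccccc1.[I-]
- Why: In this Wittig olefination the non‑stabilised ylide adds to the aldehyde at –78 °C faster than it enolises it and ignores the ester and vinyl triflate; the C5 geometry is unchanged, and its descriptor changes only through CIP priorities.

**Step 7**
- Reactants: 8
- Product: 9, methyl 3‑[(1R,5S)‑2‑formyl‑1,3‑dimethyl‑5‑(2‑methylprop‑1‑en‑1‑yl)cyclopent‑2‑en‑1‑yl]propanoate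
- Conditions: Pd(OAc)2 (10 mol %), dppp (10 mol %), CO (1 atm), Et3SiH (2 equiv), Et3N, DMF, 70 °C
- Reagents that add atoms: carbon monoxide, [C-]#[O+]
- Why: Pd‑catalysed reductive carbonylation (formylation) of the enol triflate installs the C2 carbon at the aldehyde level, so it can later be reduced selectively in the presence of the ester.

**Step 8**
- Reactants: 9
- Product: 10, methyl 3‑[(1R,3S,5S)‑2‑formyl‑1,3‑dimethyl‑5‑(2‑methylprop‑1‑en‑1‑yl)cyclopentyl]propanoate (C2 epimer mixture)
- Conditions: [(Ph3P)CuH]6 (0.5 equiv), TMSCl (3 equiv), toluene, rt; then 1 M HCl, THF, 0 °C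
- Reagents that add atoms: none
- Why: In this Stryker 1,4‑reduction of the enal, hydride attacks C3 from the top face, which carries only the 1‑CH3, because the propanoate chain and isobutenyl group block the bottom face in both envelope conformers; this pushes the 3‑CH3 down (3S), while the isolated alkene and the ester are untouched.

**Step 9**
- Reactants: 10
- Product: 11, methyl 3‑[(1R,2R,3S,5S)‑2‑(hydroxymethyl)‑1,3‑dimethyl‑5‑(2‑methylprop‑1‑en‑1‑yl)cyclopentyl]propanoate
- Conditions: DBU (0.5 equiv), CH2Cl2, rt, 12 h; then MeOH, NaBH4, 0 °C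
- Reagents that add atoms: none
- Why: Thermodynamic α‑epimerisation places the CHO trans to the 3‑CH3 and to the chain (cis only to the 1‑CH3), setting C2 as R; chemoselective borohydride reduction of the aldehyde over the ester then locks it.

**Step 10**
- Reactants: 11; 12, umbelliferone (7‑hydroxycoumarin)
- Product: 13, methyl ferulsinaate
- Conditions: 12 (1.5 equiv), PPh3 (1.6 equiv), DIAD (1.6 equiv), THF, 0 → 40 °C
- Reagents that add atoms: 12, Oc1ccc2ccc(=O)oc2c1
- Why: Mitsunobu etherification of a primary alcohol with an acidic phenol occurs at the CH2, so no stereocentre is touched.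

**Step 11**
- Reactants: 13
- Product: 14, ferulsinaic acid
- Conditions: LiOH·H2O (4 equiv), THF/MeOH/H2O 3:1:1, rt; then 1 M HCl to pH 2, 1 h
- Reagents that add atoms: lithium hydroxide, [Li+].[OH-]
- Why: Saponification cleaves the unhindered methyl ester, and any coumarin opened by hydroxide relactonises spontaneously on acidification.

## Compound list

| No. | Name | SMILES | Role |
|---|---|---|---|
| 1 | (R)‑Hajos–Parrish ketone | O=C1C=C2CCC(=O)[C@]2(C)CC1 | starting material |
| 2 | cis‑hydrindanone TBS enol ether | CC(C)(C)[Si](C)(C)OC1=C[C@@H]2CCC(=O)[C@]2(C)CC1 | intermediate |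
| 3 | 2‑methyl ketone (C2 epimers) | CC(C)(C)[Si](C)(C)OC1=C[C@@H]2CC(C)C(=O)[C@]2(C)CC1 | intermediate |
| 4 | bicyclic enol triflate | CC(C)(C)[Si](C)(C)OC1=C[C@@H]2CC(C)=C(OS(=O)(=O)C(F)(F)F)[C@]2(C)CC1 | intermediate |
| 5 | aldehyde acid | O=C[C@@H]1CC(C)=C(OS(=O)(=O)C(F)(F)F)[C@]1(C)CCC(=O)O | intermediate |
| 6 | aldehyde methyl ester | O=C[C@@H]1CC(C)=C(OS(=O)(=O)C(F)(F)F)[C@]1(C)CCC(=O)OC | intermediate |
| 7 | isopropyltriphenylphosphonium iodide | CC(C)[P+](c1ccccc1)(c1ccccc1)c1ccccc1.[I-] | starting material |
| 8 | isobutenyl enol triflate ester | CC(C)=C[C@@H]1CC(C)=C(OS(=O)(=O)C(F)(F)F)[C@]1(C)CCC(=O)OC | intermediate |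
| 9 | tetrasubstituted enal | CC(C)=C[C@@H]1CC(C)=C(C=O)[C@]1(C)CCC(=O)OC | intermediate |
| 10 | saturated aldehyde (C2 epimers) | CC(C)=C[C@@H]1C[C@H](C)C(C=O)[C@]1(C)CCC(=O)OC | intermediate |
| 11 | primary alcohol (1R,2R,3S,5S) | CC(C)=C[C@@H]1C[C@H](C)[C@@H](CO)[C@]1(C)CCC(=O)OC | intermediate |
| 12 | umbelliferone | Oc1ccc2ccc(=O)oc2c1 | starting material |
| 13 | methyl ferulsinaate | CC(C)=C[C@@H]1C[C@H](C)[C@@H](COc2ccc3ccc(=O)oc3c2)[C@]1(C)CCC(=O)OC | intermediate |
| 14 | ferulsinaic acid | CC(C)=C[C@@H]1C[C@H](C)[C@@H](COc2ccc3ccc(=O)oc3c2)[C@]1(C)CCC(=O)O | target |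

## Step count

- Total steps: 11
- Longest linear sequence: 11 (from 1)

## Steps most likely to fail, with fallbacks

1. **Step 1.** The risks are the cis/trans outcome of the Cu–H addition and slow TBSCl capture of the copper enolate.
   - Fallback: set the ring fusion by heterogeneous hydrogenation and mark C4 with oxygen instead.
   - Treat 1 with H2O2/NaOH to give the epoxide, then isomerise it with acid to the 4‑hydroxy‑enone (diosphenol).
   - Hydrogenate over Pd–C to the cis acyloin, then cleave with Pb(OAc)4/MeOH. This gives the keto aldehyde methyl ester directly.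
   - Carry out the Wittig reaction, then methylate and triflate the monocyclic keto ester (HMDS bases favour the ketone enolate), rejoining the route at 8.

2. **Step 8.** The risks are low reactivity of the tetrasubstituted enal and insufficient facial bias.
   - Fallback: bring in the 3‑CH3 as the nucleophile while C3a is still sp2.
   - Protect the enone of 1 as its dithioketal, convert C1 to the enol triflate, and carbonylate with Pd/CO/MeOH to the enoate.
   - Add Me2CuLi/TMSCl, which attacks anti to the angular methyl (as in 16α‑methyl steroids), and equilibrate the ester to trans.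
   - Reduce the ester, unmask the enone, and perform the ring cleavage afterwards.

3. **Step 7.** The risk is that formylation of the hindered triflate loses out to simple hydrogenolysis.
   - Fallback: Stille coupling of 8 with Bu3SnCH2OH gives the allylic alcohol.
   - Oxidise it with MnO2 to reach 9.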